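**Retrosynthetic overview**
1. The target is read as (+)-catechin-(4α→8)-(+)-gallocatechin-(4β→8)-(+)-catechin. The last C–C disconnection is the top interflavan bond (C4 top to C8 middle): a 3-O-acetyl-directed Friedel–Crafts union of C4-activated catechin 23 with dimer 19, then deprotection.
2. The bottom catechin is not taken from the chiral pool. Its ring C is opened at C3–C4 and O1–C2 to salicylaldehyde 10 and enal 13, which are joined in one domino oxa-Michael/aldol condensation. C3 carries a formyl group as a removable activating group, the flav-3-ene is a temporary oxidation level, and hydroboration then sets the 2,3-trans 3-OH.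
3. Enabling feature: on ring A of the bottom unit the benzylic C4 sits on C4a, ortho to C8a–O1, so O1/C8a/C4a/C4 form a salicylaldehyde pattern. The C2–C3 unit (aryl on C2, oxygen on C3) maps onto the β- and α-carbons of a cinnamaldehyde.
4. The 3,4-cis (4β→8) bond is made before ring C exists. Symmetric 3,5-bis(benzyloxy)phenol is tied to O3 of gallocatechin by a temporary diisopropylsilylene and delivered to C4 intramolecularly (a seven-membered ring not in the target, cleaved by fluoride). This also frees the single phenol that becomes O1.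
5. Ring order: temporary silylene ring (step 4), then ring C of the bottom unit (step 8); the top unit is attached with its rings intact (step 14).

Key step: step 8

Assumption: flavan numbering is used (α = face of the C2 aryl group of a 2R flavan, β = the opposite face), so the target is 2,3-trans in all three units, 3,4-trans in the top unit and 3,4-cis in the middle unit. The C4 configuration drawn for the 4-(2-ethoxyethoxy) ethers is the expected one and is lost on ionisation.

**Route**

Step 1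
Reactants: 1 (+)-gallocatechin
Product: 2 5,7,3',4',5'-penta-O-benzyl-(+)-gallocatechin
Conditions: BnBr (5.5 equiv), K2CO3, DMF, 0 °C → rt, argon
Reagents that add atoms: benzyl bromide, BrCc1ccccc1
Why: Williamson etherification under carbonate benzylates only the five phenolic hydroxyls (the C3 alcohol is not deprotonated) and leaves both stereocentres untouched.

Step 2
Reactants: 2 5,7,3',4',5'-penta-O-benzyl-(+)-gallocatechin
Product: 3 5,7,3',4',5'-penta-O-benzyl-4β-(2-ethoxyethoxy)-(+)-gallocatechin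
Conditions: DDQ (2 equiv), 2-ethoxyethanol, CH2Cl2, rt
Reagents that add atoms: 2-ethoxyethanol, CCOCCO
Why: DDQ abstracts hydride from the benzylic C4 activated by the 5,7-dioxygenated ring A and the quinone-methide cation is trapped by the alcohol (oxidative benzylic C–H etherification), giving a C4 leaving group whose configuration is irrelevant because it is ionised in step 4.

Step 3
Reactants: 3 5,7,3',4',5'-penta-O-benzyl-4β-(2-ethoxyethoxy)-(+)-gallocatechin; 4 3,5-bis(benzyloxy)phenol
Product: 6 3-O-{[3,5-bis(benzyloxy)phenoxy]diisopropylsilyl} ether of 3, via aryloxychlorosilane 5 (not isolated)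
Conditions: first 4, iPr2SiCl2 (3 equiv), imidazole, CH2Cl2, 0 °C, volatiles removed in vacuo; then 3, imidazole, DMAP, DMF, rt
Reagents that add atoms: dichlorodiisopropylsilane, CC(C)[Si](Cl)(Cl)C(C)C
Why: Two successive silyl ether formations on one silicon atom (temporary silicon tether) join the future O1 phenol to the β-oriented O3 of the gallocatechin unit; excess dichlorosilane keeps the first substitution at the mono stage and the hindered secondary alcohol displaces the remaining chloride under imidazole/DMAP.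

Step 4
Reactants: 6 3-O-{[3,5-bis(benzyloxy)phenoxy]diisopropylsilyl} ether of 3
Product: 7 cyclic diisopropylsilylene of 5,7,3',4',5'-penta-O-benzyl-4β-[2-hydroxy-4,6-bis(benzyloxy)phenyl]-(+)-gallocatechin
Conditions: TMSOTf (0.2 equiv), CH2Cl2 (0.002 M), −78 → −30 °C; Et3N, aq NaHCO3
Reagents that add atoms: none
Why: TMSOTf ionises the C4 ether to the ring A-stabilised benzylic cation and the electron-rich arene held by the short O3–Si–O tether attacks through the carbon ortho to its silyloxy group (intramolecular Friedel–Crafts alkylation closing a seven-membered silylene ring), which should place the aryl group on the β face cis to O3 because the tether removes the steric clash that disfavours β attack in untethered 2,3-trans couplings and a 3-O-silyl group cannot participate; the two ortho carbons of the symmetric arene are equivalent, and high dilution suppresses attack by C8 of another molecule.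

Step 5
Reactants: 7 cyclic diisopropylsilylene
Product: 8 5,7,3',4',5'-penta-O-benzyl-4β-[2-hydroxy-4,6-bis(benzyloxy)phenyl]-(+)-gallocatechin
Conditions: HF·pyridine, pyridine, THF, 0 °C → rt
Reagents that add atoms: none
Why: Buffered fluoride cleaves both Si–O bonds of the silylene (silyl ether cleavage), returning the C3 alcohol and unveiling the single phenol that will become O1 of the bottom unit, while the C4–aryl bond is not ionised under these mild conditions.

Step 6
Reactants: 8 5,7,3',4',5'-penta-O-benzyl-4β-[2-hydroxy-4,6-bis(benzyloxy)phenyl]-(+)-gallocatechin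
Product: 10 5,7,3',4',5'-penta-O-benzyl-4β-[3-formyl-2-hydroxy-4,6-bis(benzyloxy)phenyl]-(+)-gallocatechin, via salicyl alcohol 9 (not isolated)
Conditions: MgCl2, Et3N, (CH2O)n, THF, reflux; dilute HCl work-up
Reagents that add atoms: paraformaldehyde (as formaldehyde), C=O
Why: The magnesium phenoxide directs formaldehyde to the position ortho to the free phenol and the salicyl alcohol is oxidised in place by hydride transfer to a second formaldehyde (magnesium-mediated ortho-formylation of phenols); the only free ortho carbon of 8 is the future C4a, so the aldehyde carbon becomes C4 of the bottom unit.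

Step 7
Reactants: 11 3,4-bis(benzyloxy)benzaldehyde; 12 (triphenylphosphoranylidene)acetaldehyde
Product: 13 (E)-3-[3,4-bis(benzyloxy)phenyl]prop-2-enal
Conditions: toluene, 80 °C
Reagents that add atoms: none
Why: Wittig olefination with the stabilised formyl ylide gives the (E)-cinnamaldehyde selectively.

Step 8
Reactants: 10 5,7,3',4',5'-penta-O-benzyl-4β-[3-formyl-2-hydroxy-4,6-bis(benzyloxy)phenyl]-(+)-gallocatechin; 13 (E)-3-[3,4-bis(benzyloxy)phenyl]prop-2-enal
Product: 16 nona-O-benzyl (+)-gallocatechin-(4β→8)-(3-formylflav-3-ene) with the C2 aryl group of the new unit α, via oxa-Michael enamine 14 (not isolated), via aldol adduct 15 (not isolated)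
Conditions: (S)-α,α-diphenylprolinol trimethylsilyl ether (30 mol %), 2-nitrobenzoic acid (30 mol %), 4 Å MS, toluene, 0 °C → rt
Reagents that add atoms: none
Why: The secondary amine condenses with enal 13 to an (E)-iminium ion, the ring A phenol oxygen of 10 adds to its β-carbon (oxa-Michael, O1–C2 bond), and the resulting enamine 14 attacks the neighbouring aryl aldehyde carbon C4 through its α-carbon C3 in an intramolecular aldol reaction that is pulled forward by loss of water and release of the catalyst. The closest known reaction type is the diarylprolinol silyl ether-catalysed domino oxa-Michael/aldol condensation of salicylaldehydes with cinnamaldehydes to 2-aryl-2H-chromene-3-carbaldehydes. Ring C of the bottom unit is closed by the C3–C4 bond in a 6-(enolexo)-exo-trig aldol closure. The only new stereocentre that persists, C2, is set in the oxa-Michael step by the catalyst: its diphenyl(silyloxy)methyl group shields one face of the iminium ion so that the phenol adds to the opposite face, which with the (S)-catalyst should place the 3,4-bis(benzyloxy)phenyl group α as in catechin (C3 and C4 of adduct 15 are lost on dehydration). The step needs attack by the one phenol of 10 and not by the C3 alcohol of the gallocatechin unit, and catalyst control over the remote stereocentres, which are secured by the far higher Michael donor ability of a phenol under iminium catalysis and by the distance between the reacting site and the existing stereocentres. The formyl group left on C3 is the activating group of the closure and is removed in step 9.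

Step 9
Reactants: 16 nona-O-benzyl (+)-gallocatechin-(4β→8)-(3-formylflav-3-ene)
Product: 17 nona-O-benzyl (+)-gallocatechin-(4β→8)-flav-3-ene (C2 aryl of the flavene α)
Conditions: RhCl(PPh3)3 (1.1 equiv), toluene, 80 °C
Reagents that add atoms: none
Why: RhCl(PPh3)3 adds oxidatively into the formyl C–H bond, extrudes CO and eliminates the vinyl C–H bond (Tsuji–Wilkinson decarbonylation), which removes the activating group from C3 with the C3=C4 double bond, the benzyl ethers and the C2 stereocentre left in place.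

Step 10
Reactants: 17 nona-O-benzyl (+)-gallocatechin-(4β→8)-flav-3-ene
Product: 19 nona-O-benzyl (+)-gallocatechin-(4β→8)-(+)-catechin, via C3 alkylborane 18 (not isolated)
Conditions: BH3·THF (excess), THF, 0 °C → rt; then aq NaOH, H2O2, 0 °C
Reagents that add atoms: borane–tetrahydrofuran (boron of 18 only), B.C1CCOC1; hydrogen peroxide, OO
Why: Borane adds to the styrene-type double bond with boron on C3 (away from the benzylic carbon on the electron-rich ring A) and from the face anti to the C2 aryl group, and oxidation with retention gives the 2,3-trans alcohol of the catechin unit (hydroboration–oxidation under substrate control by C2).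

Step 11
Reactants: 20 (+)-catechin
Product: 21 5,7,3',4'-tetra-O-benzyl-(+)-catechin
Conditions: BnBr (4.4 equiv), K2CO3, DMF, 0 °C → rt, argon
Reagents that add atoms: benzyl bromide, BrCc1ccccc1
Why: The same phenol-selective Williamson benzylation as in step 1.

Step 12
Reactants: 21 5,7,3',4'-tetra-O-benzyl-(+)-catechin
Product: 22 5,7,3',4'-tetra-O-benzyl-4β-(2-ethoxyethoxy)-(+)-catechin
Conditions: DDQ (2 equiv), 2-ethoxyethanol, CH2Cl2, rt
Reagents that add atoms: 2-ethoxyethanol, CCOCCO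
Why: The same DDQ-mediated benzylic C–H etherification as in step 2 gives the C4 leaving group of the top unit.

Step 13
Reactants: 22 5,7,3',4'-tetra-O-benzyl-4β-(2-ethoxyethoxy)-(+)-catechin
Product: 23 3-O-acetyl-5,7,3',4'-tetra-O-benzyl-4β-(2-ethoxyethoxy)-(+)-catechin
Conditions: Ac2O, pyridine, DMAP (cat.), rt
Reagents that add atoms: acetic anhydride, CC(=O)OC(C)=O
Why: Standard acetylation of the C3 alcohol installs the acyl group that will shield the β face of the C4 cation by neighbouring-group participation.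

Step 14
Reactants: 19 nona-O-benzyl (+)-gallocatechin-(4β→8)-(+)-catechin; 23 3-O-acetyl-5,7,3',4'-tetra-O-benzyl-4β-(2-ethoxyethoxy)-(+)-catechin
Product: 24 3-O-acetyl-trideca-O-benzyl-(+)-catechin-(4α→8)-(+)-gallocatechin-(4β→8)-(+)-catechin (acetate on the top unit)
Conditions: 19 (2 equiv, excess recovered), 23 (1 equiv), TMSOTf (0.2 equiv), CH2Cl2, −78 °C; Et3N
Reagents that add atoms: none
Why: TMSOTf ionises the C4 ether of 23, the 3-O-acetyl group blocks the β face as an acyloxonium ion, and C8 of the gallocatechin ring A of 19, the most nucleophilic free arene position (the C6 positions are much less reactive and C8 of the bottom unit is substituted), attacks from the α face to give the 3,4-trans (4α→8) bond (Friedel–Crafts alkylation).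

Step 15
Reactants: 24 3-O-acetyl-trideca-O-benzyl trimer
Product: 25 trideca-O-benzyl-(+)-catechin-(4α→8)-(+)-gallocatechin-(4β→8)-(+)-catechin
Conditions: NaOMe (cat.), MeOH/THF, rt → 40 °C
Reagents that add atoms: none
Why: Methoxide-catalysed transesterification (Zemplén conditions) removes the acetate without affecting benzyl ethers, interflavan bonds or stereocentres.

Step 16
Reactants: 25 trideca-O-benzyl trimer
Product: 26 (+)-catechin-(4α→8)-(+)-gallocatechin-(4β→8)-(+)-catechin (target)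
Conditions: H2 (1 atm), Pd(OH)2/C, THF/MeOH/H2O, rt; filtration, lyophilisation
Reagents that add atoms: none
Why: Hydrogenolysis over Pd(OH)2/C cleaves the thirteen benzyl ethers under neutral conditions at ambient temperature and pressure, under which the benzylic C2–O1 bonds and the interflavan C–C bonds survive.

**Compound list**

1 | (+)-gallocatechin (2,3-trans, 2R,3S) | Oc1cc(O)c2c(c1)O[C@H](c1cc(O)c(O)c(O)c1)[C@@H](O)C2 | starting material
2 | 5,7,3',4',5'-penta-O-benzyl-(+)-gallocatechin (3-OH free) | c3ccccc3COc1cc(OCc3ccccc3)c2c(c1)O[C@H](c1cc(OCc3ccccc3)c(OCc3ccccc3)c(OCc3ccccc3)c1)[C@@H](O)C2 | intermediate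
3 | 5,7,3',4',5'-penta-O-benzyl-4β-(2-ethoxyethoxy)-(+)-gallocatechin (2,3-trans, C4 ether cis to 3-OH) | c3ccccc3COc1cc(OCc3ccccc3)c2c(c1)O[C@H](c1cc(OCc3ccccc3)c(OCc3ccccc3)c(OCc3ccccc3)c1)[C@@H](O)[C@H]2OCCOCC | intermediate
4 | 3,5-bis(benzyloxy)phenol | Oc1cc(OCc2ccccc2)cc(OCc2ccccc2)c1 | starting material
5 | [3,5-bis(benzyloxy)phenoxy]chlorodiisopropylsilane | CC(C)[Si](Cl)(C(C)C)Oc1cc(OCc2ccccc2)cc(OCc2ccccc2)c1 | intermediate
6 | 3-O-{[3,5-bis(benzyloxy)phenoxy]diisopropylsilyl} ether of 3 | c3ccccc3COc1cc(OCc3ccccc3)c2c(c1)O[C@H](c1cc(OCc3ccccc3)c(OCc3ccccc3)c(OCc3ccccc3)c1)[C@@H](O[Si](C(C)C)(C(C)C)Oc1cc(OCc3ccccc3)cc(OCc3ccccc3)c1)[C@H]2OCCOCC | intermediate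
7 | cyclic diisopropylsilylene bridging O3 and the aryl 2-oxygen of penta-O-benzyl-4β-[2-hydroxy-4,6-bis(benzyloxy)phenyl]-(+)-gallocatechin (aryl at C4 cis to O3) | c3ccccc3COc1cc(OCc3ccccc3)c2c(c1)O[C@H](c1cc(OCc3ccccc3)c(OCc3ccccc3)c(OCc3ccccc3)c1)[C@@H](O4)[C@H]2c1c(O[Si]4(C(C)C)C(C)C)cc(OCc3ccccc3)cc1OCc3ccccc3 | intermediate
8 | 5,7,3',4',5'-penta-O-benzyl-4β-[2-hydroxy-4,6-bis(benzyloxy)phenyl]-(+)-gallocatechin (2,3-trans-3,4-cis) | c3ccccc3COc1cc(OCc3ccccc3)c2c(c1)O[C@H](c1cc(OCc3ccccc3)c(OCc3ccccc3)c(OCc3ccccc3)c1)[C@@H](O)[C@H]2c1c(O)cc(OCc3ccccc3)cc1OCc3ccccc3 | intermediate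
9 | 5,7,3',4',5'-penta-O-benzyl-4β-[2-hydroxy-3-(hydroxymethyl)-4,6-bis(benzyloxy)phenyl]-(+)-gallocatechin | c3ccccc3COc1cc(OCc3ccccc3)c2c(c1)O[C@H](c1cc(OCc3ccccc3)c(OCc3ccccc3)c(OCc3ccccc3)c1)[C@@H](O)[C@H]2c1c(O)c(CO)c(OCc3ccccc3)cc1OCc3ccccc3 | intermediate
10 | 5,7,3',4',5'-penta-O-benzyl-4β-[3-formyl-2-hydroxy-4,6-bis(benzyloxy)phenyl]-(+)-gallocatechin | c3ccccc3COc1cc(OCc3ccccc3)c2c(c1)O[C@H](c1cc(OCc3ccccc3)c(OCc3ccccc3)c(OCc3ccccc3)c1)[C@@H](O)[C@H]2c1c(O)c(C=O)c(OCc3ccccc3)cc1OCc3ccccc3 | intermediate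
11 | 3,4-bis(benzyloxy)benzaldehyde | O=Cc1ccc(OCc2ccccc2)c(OCc2ccccc2)c1 | starting material
12 | (triphenylphosphoranylidene)acetaldehyde | O=CC=P(c1ccccc1)(c1ccccc1)c1ccccc1 | starting material
13 | (E)-3-[3,4-bis(benzyloxy)phenyl]prop-2-enal | O=C/C=C/c1ccc(OCc2ccccc2)c(OCc2ccccc2)c1 | intermediate
14 | oxa-Michael enamine: phenol oxygen of 10 bonded to the benzylic carbon of an (E)-3-[(S)-2-(diphenyl(trimethylsilyloxy)methyl)pyrrolidin-1-yl]-1-[3,4-bis(benzyloxy)phenyl]prop-2-enyl group (new centre catechin-type) | c3ccccc3COc1cc(OCc3ccccc3)c2c(c1)O[C@H](c1cc(OCc3ccccc3)c(OCc3ccccc3)c(OCc3ccccc3)c1)[C@@H](O)[C@H]2c1c(O[C@H](c4ccc(OCc3ccccc3)c(OCc3ccccc3)c4)/C=C/N4CCC[C@H]4C(c3ccccc3)(c3ccccc3)O[Si](C)(C)C)c(C=O)c(OCc3ccccc3)cc1OCc3ccccc3 | intermediate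
15 | aldol adduct: nona-O-benzyl (+)-gallocatechin-(4β→8)-(4-hydroxyflavan-3-carbaldehyde), C3 and C4 of the new ring as mixtures, drawn as the free aldehyde | c3ccccc3COc1cc(OCc3ccccc3)c2c(c1)O[C@H](c1cc(OCc3ccccc3)c(OCc3ccccc3)c(OCc3ccccc3)c1)[C@@H](O)[C@H]2c1c(OCc3ccccc3)cc(OCc3ccccc3)c2c1O[C@H](c1ccc(OCc3ccccc3)c(OCc3ccccc3)c1)C(C=O)C2O | intermediate
16 | nona-O-benzyl (+)-gallocatechin-(4β→8)-(3-formylflav-3-ene); bottom unit is a 5,7-bis(benzyloxy)-2-[3,4-bis(benzyloxy)phenyl]-2H-chromene-3-carbaldehyde linked through C8, C2 aryl α | c3ccccc3COc1cc(OCc3ccccc3)c2c(c1)O[C@H](c1cc(OCc3ccccc3)c(OCc3ccccc3)c(OCc3ccccc3)c1)[C@@H](O)[C@H]2c1c(OCc3ccccc3)cc(OCc3ccccc3)c2c1O[C@H](c1ccc(OCc3ccccc3)c(OCc3ccccc3)c1)C(C=O)=C2 | intermediate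
17 | nona-O-benzyl (+)-gallocatechin-(4β→8)-flav-3-ene (bottom unit 5,7,3',4'-tetrabenzyloxyflav-3-ene, C2 aryl α) | c3ccccc3COc1cc(OCc3ccccc3)c2c(c1)O[C@H](c1cc(OCc3ccccc3)c(OCc3ccccc3)c(OCc3ccccc3)c1)[C@@H](O)[C@H]2c1c(OCc3ccccc3)cc(OCc3ccccc3)c2c1O[C@H](c1ccc(OCc3ccccc3)c(OCc3ccccc3)c1)C=C2 | intermediate
18 | C3 alkylborane of 17 (boron on C3 of the bottom unit, trans to the C2 aryl group; drawn as the monoalkylborane) | c3ccccc3COc1cc(OCc3ccccc3)c2c(c1)O[C@H](c1cc(OCc3ccccc3)c(OCc3ccccc3)c(OCc3ccccc3)c1)[C@@H](O)[C@H]2c1c(OCc3ccccc3)cc(OCc3ccccc3)c2c1O[C@H](c1ccc(OCc3ccccc3)c(OCc3ccccc3)c1)[C@@H](B)C2 | intermediate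
19 | nona-O-benzyl (+)-gallocatechin-(4β→8)-(+)-catechin (both 3-OH free) | c3ccccc3COc1cc(OCc3ccccc3)c2c(c1)O[C@H](c1cc(OCc3ccccc3)c(OCc3ccccc3)c(OCc3ccccc3)c1)[C@@H](O)[C@H]2c1c(OCc3ccccc3)cc(OCc3ccccc3)c2c1O[C@H](c1ccc(OCc3ccccc3)c(OCc3ccccc3)c1)[C@@H](O)C2 | intermediate
20 | (+)-catechin (2R,3S) | Oc1cc(O)c2c(c1)O[C@H](c1ccc(O)c(O)c1)[C@@H](O)C2 | starting material
21 | 5,7,3',4'-tetra-O-benzyl-(+)-catechin | c3ccccc3COc1cc(OCc3ccccc3)c2c(c1)O[C@H](c1ccc(OCc3ccccc3)c(OCc3ccccc3)c1)[C@@H](O)C2 | intermediate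
22 | 5,7,3',4'-tetra-O-benzyl-4β-(2-ethoxyethoxy)-(+)-catechin | c3ccccc3COc1cc(OCc3ccccc3)c2c(c1)O[C@H](c1ccc(OCc3ccccc3)c(OCc3ccccc3)c1)[C@@H](O)[C@H]2OCCOCC | intermediate
23 | 3-O-acetyl-5,7,3',4'-tetra-O-benzyl-4β-(2-ethoxyethoxy)-(+)-catechin | c3ccccc3COc1cc(OCc3ccccc3)c2c(c1)O[C@H](c1ccc(OCc3ccccc3)c(OCc3ccccc3)c1)[C@@H](OC(C)=O)[C@H]2OCCOCC | intermediate
24 | 3-O-acetyl-trideca-O-benzyl-(+)-catechin-(4α→8)-(+)-gallocatechin-(4β→8)-(+)-catechin (acetate on top unit) | c3ccccc3COc1cc(OCc3ccccc3)c2c(c1)O[C@H](c1ccc(OCc3ccccc3)c(OCc3ccccc3)c1)[C@@H](OC(C)=O)[C@@H]2c1c(OCc3ccccc3)cc(OCc3ccccc3)c2c1O[C@H](c1cc(OCc3ccccc3)c(OCc3ccccc3)c(OCc3ccccc3)c1)[C@@H](O)[C@H]2c1c(OCc3ccccc3)cc(OCc3ccccc3)c2c1O[C@H](c1ccc(OCc3ccccc3)c(OCc3ccccc3)c1)[C@@H](O)C2 | intermediate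
25 | trideca-O-benzyl-(+)-catechin-(4α→8)-(+)-gallocatechin-(4β→8)-(+)-catechin | c3ccccc3COc1cc(OCc3ccccc3)c2c(c1)O[C@H](c1ccc(OCc3ccccc3)c(OCc3ccccc3)c1)[C@@H](O)[C@@H]2c1c(OCc3ccccc3)cc(OCc3ccccc3)c2c1O[C@H](c1cc(OCc3ccccc3)c(OCc3ccccc3)c(OCc3ccccc3)c1)[C@@H](O)[C@H]2c1c(OCc3ccccc3)cc(OCc3ccccc3)c2c1O[C@H](c1ccc(OCc3ccccc3)c(OCc3ccccc3)c1)[C@@H](O)C2 | intermediate
26 | (+)-catechin-(4α→8)-(+)-gallocatechin-(4β→8)-(+)-catechin | Oc1cc(O)c2c(c1)O[C@H](c1ccc(O)c(O)c1)[C@@H](O)[C@@H]2c1c(O)cc(O)c2c1O[C@H](c1cc(O)c(O)c(O)c1)[C@@H](O)[C@H]2c1c(O)cc(O)c2c1O[C@H](c1ccc(O)c(O)c1)[C@@H](O)C2 | target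

**Totals and risks**

Total step count: 16.
Longest linear sequence: 12 steps (steps 1–6, 8–10, 14–16, from (+)-gallocatechin).

Steps most likely to fail:

Step 8. The oxa-Michael addition of the hindered, hydrogen-bonded phenol is reversible and may outrun the aldol closure onto the electron-rich, doubly ortho-substituted aldehyde; catalyst control at C2 may also be eroded by this reversibility. The fallback sets out from 10 and returns at 17, making the two bonds in separate steps. Enal 13 is reduced (NaBH4, CeCl3·7H2O, MeOH) to (E)-3-[3,4-bis(benzyloxy)phenyl]prop-2-en-1-ol F1 and converted (ClCO2Me, pyridine) into (E)-3-[3,4-bis(benzyloxy)phenyl]allyl methyl carbonate F2. Iridium-catalysed asymmetric allylic etherification of the phenoxide of 10 with F2 ([Ir(cod)Cl]2, a chiral binaphthol-derived phosphoramidite of the enantiomeric series that gives the catechin-type centre, base, THF) should give the branched 1-arylallyl aryl ether F3. Wittig methylenation of its aldehyde (Ph3P=CH2, THF) gives the ortho-vinyl diene F4. Ring-closing metathesis (second-generation Grubbs catalyst, CH2Cl2, 40 °C) then closes the same C3–C4 bond as a double bond and gives 17 directly, so that step 9 is not needed.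

Step 4. The tethered arene may attack the α face of the cation (trans-fused silylene), or intermolecular arylation may compete, so that the 3,4-cis relationship is not secured. The fallback sets out from 4 and returns at 8, moving the stereochemical problem from C4 to C3. (−)-Epigallocatechin F5 is benzylated as in step 1 to 5,7,3',4',5'-penta-O-benzyl-(−)-epigallocatechin F6 and oxidised as in step 2 to its 4β-(2-ethoxyethoxy) ether F7. In this 2,3-cis series untethered arylation is inherently β-selective: phenol 4 with TMSOTf (CH2Cl2, −78 → −20 °C; O-alkylation followed by O→C migration to the ortho carbon) should give the 2,3-cis-3,4-trans adduct 4β-[2-hydroxy-4,6-bis(benzyloxy)phenyl]-penta-O-benzyl-epigallocatechin F8. Swern oxidation of the C3 alcohol gives the flavan-3-one F9, and reduction with LiBH(s-Bu)3 (L-Selectride, THF, −78 °C), with hydride entering anti to the pseudo-axial 4β-aryl group, should give the 3β-alcohol, which is 8.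

Step 9. At the temperature of the decarbonylation the 2H-chromene may open and re-close reversibly (6π-electrocyclic ring opening), which would scramble C2, or the double bond may migrate out of the C3–C4 position. The fallback sets out from 16 and returns at 19: the formyl carbon is kept through the reduction stage and excised oxidatively. Conjugate reduction of 16 ([(Ph3P)CuH]6, toluene, rt, then equilibration of the epimerisable C3 on mildly acidic work-up) should give the 2,3-trans 3-formylflavan dimer F10. Baeyer–Villiger oxidation (mCPBA, Na2HPO4, CH2Cl2, 0 °C) migrates the secondary C3 with retention to the C3 formate F11, and methanolysis (KHCO3, MeOH, rt) gives 19, so that 17 and step 10 are bypassed.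

Further compounds
F1 | step 8 | (E)-3-[3,4-bis(benzyloxy)phenyl]prop-2-en-1-ol | OC/C=C/c1ccc(OCc2ccccc2)c(OCc2ccccc2)c1
F2 | step 8 | (E)-3-[3,4-bis(benzyloxy)phenyl]allyl methyl carbonate | COC(=O)OC/C=C/c1ccc(OCc2ccccc2)c(OCc2ccccc2)c1
F3 | step 8 | aryl ether of 10 with a 1-[3,4-bis(benzyloxy)phenyl]prop-2-enyl group on the phenol oxygen (catechin-type centre) | c3ccccc3COc1cc(OCc3ccccc3)c2c(c1)O[C@H](c1cc(OCc3ccccc3)c(OCc3ccccc3)c(OCc3ccccc3)c1)[C@@H](O)[C@H]2c1c(O[C@H](c4ccc(OCc3ccccc3)c(OCc3ccccc3)c4)C=C)c(C=O)c(OCc3ccccc3)cc1OCc3ccccc3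
F4 | step 8 | diene: F3 with the formyl group converted into a vinyl group | c3ccccc3COc1cc(OCc3ccccc3)c2c(c1)O[C@H](c1cc(OCc3ccccc3)c(OCc3ccccc3)c(OCc3ccccc3)c1)[C@@H](O)[C@H]2c1c(O[C@H](c4ccc(OCc3ccccc3)c(OCc3ccccc3)c4)C=C)c(C=C)c(OCc3ccccc3)cc1OCc3ccccc3
F5 | step 4 | (−)-epigallocatechin (2,3-cis, 2R,3R) | Oc1cc(O)c2c(c1)O[C@H](c1cc(O)c(O)c(O)c1)[C@H](O)C2
F6 | step 4 | 5,7,3',4',5'-penta-O-benzyl-(−)-epigallocatechin | c3ccccc3COc1cc(OCc3ccccc3)c2c(c1)O[C@H](c1cc(OCc3ccccc3)c(OCc3ccccc3)c(OCc3ccccc3)c1)[C@H](O)C2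
F7 | step 4 | 5,7,3',4',5'-penta-O-benzyl-4β-(2-ethoxyethoxy)-(−)-epigallocatechin | c3ccccc3COc1cc(OCc3ccccc3)c2c(c1)O[C@H](c1cc(OCc3ccccc3)c(OCc3ccccc3)c(OCc3ccccc3)c1)[C@H](O)[C@H]2OCCOCC
F8 | step 4 | 5,7,3',4',5'-penta-O-benzyl-4β-[2-hydroxy-4,6-bis(benzyloxy)phenyl]-(−)-epigallocatechin (2,3-cis-3,4-trans) | c3ccccc3COc1cc(OCc3ccccc3)c2c(c1)O[C@H](c1cc(OCc3ccccc3)c(OCc3ccccc3)c(OCc3ccccc3)c1)[C@H](O)[C@H]2c1c(O)cc(OCc3ccccc3)cc1OCc3ccccc3
F9 | step 4 | corresponding flavan-3-one (C2 aryl α, C4 aryl β) | c3ccccc3COc1cc(OCc3ccccc3)c2c(c1)O[C@H](c1cc(OCc3ccccc3)c(OCc3ccccc3)c(OCc3ccccc3)c1)C(=O)[C@H]2c1c(O)cc(OCc3ccccc3)cc1OCc3ccccc3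
F10 | step 9 | nona-O-benzyl (+)-gallocatechin-(4β→8)-(2,3-trans-3-formylflavan) | c3ccccc3COc1cc(OCc3ccccc3)c2c(c1)O[C@H](c1cc(OCc3ccccc3)c(OCc3ccccc3)c(OCc3ccccc3)c1)[C@@H](O)[C@H]2c1c(OCc3ccccc3)cc(OCc3ccccc3)c2c1O[C@H](c1ccc(OCc3ccccc3)c(OCc3ccccc3)c1)[C@@H](C=O)C2
F11 | step 9 | C3 formate of 19 (formate on the bottom unit) | c3ccccc3COc1cc(OCc3ccccc3)c2c(c1)O[C@H](c1cc(OCc3ccccc3)c(OCc3ccccc3)c(OCc3ccccc3)c1)[C@@H](O)[C@H]2c1c(OCc3ccccc3)cc(OCc3ccccc3)c2c1O[C@H](c1ccc(OCc3ccccc3)c(OCc3ccccc3)c1)[C@@H](OC=O)C2
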